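Ring B is cut as a formal [4+2] (labdane numbering): the C10–C5–C6–C7 arm of a ring A aldehyde plus the C8=C9 olefin of an enal that already carries C17 and the complete C11–C16 side chain. In one operation an iron-hydride HAT radical–polar crossover annulation makes C9–C10 by Giese addition of the tertiary C10 radical and C7–C8 by aldol closure, creating ring B, the quaternary C10 and C9. The step exploits the C17-oxygenated C7=C8 olefin of ring B (an aldol-condensation retron) lying 1,3 to the methyl-bearing quaternary C10. The precursors are [(1S)-2,6,6-trimethylcyclohex-2-en-1-yl]acetaldehyde and methyl (2E,6E)-3-methyl-8-oxoocta-2,6-dienoate.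

Key step: step 5

Remark: methyl (2E)-geranate of E-isomer grade and 2,4,4-trimethylcyclohex-2-en-1-one are taken as catalogue compounds; α/β descriptors refer to the usual labdane drawing (10β-CH3 up).

Step 1
Reactants: 1 methyl (2E)-3,7-dimethylocta-2,6-dienoate (methyl geranate)
Product: 2 methyl (2E,6E)-3-methyl-8-oxoocta-2,6-dienoate
Conditions: (E)-crotonaldehyde (5 equiv), second-generation Hoveyda–Grubbs catalyst (H2IMes)Cl2Ru(=CH-C6H4-2-Oi-Pr) (5 mol %), CH2Cl2, 40 °C
Reagents that add atoms: (E)-crotonaldehyde, C/C=C/C=O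
Why: Olefin cross-metathesis: only the electron-rich isopropylidene end of 1 can enter the ruthenium carbene cycle (the conjugated trisubstituted enoate olefin is inert), and the new conjugated enal should form as the thermodynamically preferred E isomer.

Step 2
Reactants: 3 2,4,4-trimethylcyclohex-2-en-1-one
Product: 4 (1R)-2,4,4-trimethylcyclohex-2-en-1-ol
Conditions: (S)-2-methyl-CBS-oxazaborolidine (10 mol %), BH3·SMe2, THF, −20 °C; MeOH quench
Reagents that add atoms: none
Why: Corey–Bakshi–Shibata reduction: the ketone binds the oxazaborolidine with the 2-methylvinyl arm as the large group, so the (S)-catalyst should deliver hydride to the face that gives the (1R)-carbinol.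

Step 3
Reactants: 4 (1R)-2,4,4-trimethylcyclohex-2-en-1-ol
Product: 6 ethyl [(1S)-2,6,6-trimethylcyclohex-2-en-1-yl]acetate, via mixed ketene acetal 5 (not isolated)
Conditions: CH3C(OEt)3 (7 equiv), EtCO2H (cat.), 140 °C, EtOH distilled off
Reagents that add atoms: triethyl orthoacetate, CC(OCC)(OCC)OCC
Why: Johnson–Claisen rearrangement: the suprafacial [3,3] shift of 5 transfers the C–O configuration to the new C–C bond at the ring carbon next to the gem-dimethyl group (C5 of the target, S) and moves the olefin to C1=C10.

Step 4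
Reactants: 6 ethyl [(1S)-2,6,6-trimethylcyclohex-2-en-1-yl]acetate
Product: 7 [(1S)-2,6,6-trimethylcyclohex-2-en-1-yl]acetaldehyde
Conditions: i-Bu2AlH (1.1 equiv), CH2Cl2, −78 °C; aq. KNaC4H4O6
Reagents that add atoms: none
Why: Half-reduction of an ester with i-Bu2AlH at −78 °C should stop at the aldehyde level after aqueous work-up; the C5 stereocentre is not α to the carbonyl and cannot epimerise.

Step 5
Reactants: 7 [(1S)-2,6,6-trimethylcyclohex-2-en-1-yl]acetaldehyde; 2 methyl (2E,6E)-3-methyl-8-oxoocta-2,6-dienoate
Product: 10 methyl 7-hydroxy-17-oxolabd-13E-en-15-oate (C7/C8 epimer mixture), via C10 tertiary radical 8 (not isolated), via C8 enolate of the Giese adduct 9 (not isolated)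
Conditions: Fe(acac)3 (30 mol %), PhSiH3 (2.5 equiv), 2 (2.5 equiv), EtOH/(CH2OH)2, 0 °C to rt
Reagents that add atoms: none
Why: Metal-hydride hydrogen atom transfer from the iron hydride to C1 of the ring olefin of 7 gives the tertiary C10 radical 8, which adds to the enal β-carbon C9 of 2; divalent iron reduces the α-formyl radical to enolate 9, whose C8 closes onto the C7 aldehyde. The closest known reaction type is the HAT-initiated radical–polar crossover (Giese–aldol) annulation of γ,δ-unsaturated aldehydes with enals or enones. Ring B is closed in the aldol stage by a 6-(enolexo)-exo-trig attack, after the intermolecular C9–C10 bond has supplied the sixth atom. C10 is controlled by the C5 stereocentre and the C4 gem-dimethyl group: the enal enters the planar radical trans to the C5 acetaldehyde arm and away from the syn-axial C4 methyl, so C20 ends axial (10β) on a trans-fused decalin. C9 is fixed in the same radical addition through an open transition state in which H9 faces the crowded C5–C6 sector, the planar enal terminus C8 lies anti to C5 and the C11 chain anti to C20, which leads to the 9β side chain; this is the least secured element, C7 and C8 form as mixtures that step 6 erases, and a C9 epimer would be removed at 12. The step needs HAT only at the electron-rich ring olefin and Giese addition only at the β-monosubstituted enal, which the electron-poor β,β-disubstituted enoate olefin of 2 secures by polarity and substitution, while the regiochemistry of both bond formations follows from the polarity of the nucleophilic tertiary radical and of the enolate.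

Step 6
Reactants: 10 methyl 7-hydroxy-17-oxolabd-13E-en-15-oate (C7/C8 epimer mixture)
Product: 12 methyl (5S,9R,10S)-17-oxolabda-7,13E-dien-15-oate, via C7 mesylate 11 (not isolated)
Conditions: MsCl, Et3N, CH2Cl2, 0 °C; then DBU, rt
Reagents that add atoms: none
Why: E1cB dehydration of the aldol: DBU removes the acidic C8–H next to the formyl group and expels the C7 mesylate, which should give the conjugated C7=C8 enal from every C7/C8 diastereomer, while the non-acidic C9–H is untouched.

Step 7
Reactants: 12 methyl (5S,9R,10S)-17-oxolabda-7,13E-dien-15-oate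
Product: 13 (5S,9R,10S)-labda-7,13E-diene-15,17-diol
Conditions: i-Bu2AlH (5 equiv), CH2Cl2, −78 to 0 °C; aq. KNaC4H4O6
Reagents that add atoms: none
Why: i-Bu2AlH reduces the enal and the enoate by 1,2-addition only, so both allylic alcohols should form without change at either trisubstituted olefin or at any stereocentre.

Step 8
Reactants: 13 (5S,9R,10S)-labda-7,13E-diene-15,17-diol
Product: 14 (5S,9R,10S)-labda-7,13E-diene-15,17-diyl diacetate (CNP0257931.1)
Conditions: Ac2O, pyridine, DMAP (cat.), CH2Cl2, rt
Reagents that add atoms: acetic anhydride, CC(=O)OC(C)=O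
Why: DMAP-catalysed acylation of the two primary allylic alcohols is a standard esterification that touches no stereocentre.

Compound list
1 | methyl (2E)-3,7-dimethylocta-2,6-dienoate (methyl geranate) | COC(=O)/C=C(\C)CCC=C(C)C | starting material
2 | methyl (2E,6E)-3-methyl-8-oxoocta-2,6-dienoate | COC(=O)/C=C(\C)CC/C=C/C=O | intermediate
3 | 2,4,4-trimethylcyclohex-2-en-1-one | CC1=CC(C)(C)CCC1=O | starting material
4 | (1R)-2,4,4-trimethylcyclohex-2-en-1-ol | O[C@@H]1CCC(C)(C)C=C1C | intermediate
5 | (1R)-2,4,4-trimethylcyclohex-2-en-1-yl 1-ethoxyethenyl ether (mixed ketene acetal, formed in the flask) | C=C(OCC)O[C@@H]1CCC(C)(C)C=C1C | intermediate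
6 | ethyl [(1S)-2,6,6-trimethylcyclohex-2-en-1-yl]acetate | CCOC(=O)C[C@H]1C(C)(C)CCC=C1C | intermediate
7 | [(1S)-2,6,6-trimethylcyclohex-2-en-1-yl]acetaldehyde | O=CC[C@H]1C(C)(C)CCC=C1C | intermediate
8 | tertiary C10 radical from H-atom transfer to C1 of 7, C5 unchanged (formed in the flask) | C[C]1CCCC(C)(C)[C@@H]1CC=O | intermediate
9 | C8 formyl enolate of the Giese adduct of 8 and 2, iron counter-ion omitted; C5, C9, C10 as in 10 (formed in the flask) | COC(=O)/C=C(\C)CC[C@@H](C=C[O-])[C@@]1(C)CCCC(C)(C)[C@@H]1CC=O | intermediate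
10 | methyl 7-hydroxy-17-oxolabd-13E-en-15-oate; 5α-H, 9α-H (9β side chain), 10β-CH3, trans-decalin; C7/C8 epimer mixture | COC(=O)/C=C(\C)CC[C@H]1C(C=O)C(O)C[C@H]2C(C)(C)CCC[C@]12C | intermediate
11 | C7 methanesulfonate of 10, same ring stereochemistry (formed in the flask) | COC(=O)/C=C(\C)CC[C@H]1C(C=O)C(OS(C)(=O)=O)C[C@H]2C(C)(C)CCC[C@]12C | intermediate
12 | methyl (5S,9R,10S)-17-oxolabda-7,13E-dien-15-oate | COC(=O)/C=C(\C)CC[C@H]1C(C=O)=CC[C@H]2C(C)(C)CCC[C@]12C | intermediate
13 | (5S,9R,10S)-labda-7,13E-diene-15,17-diol | OC/C=C(\C)CC[C@H]1C(CO)=CC[C@H]2C(C)(C)CCC[C@]12C | intermediate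
14 | (5S,9R,10S)-labda-7,13E-diene-15,17-diyl diacetate (CNP0257931.1) | CC(=O)OC/C=C(\C)CC[C@H]1C(COC(C)=O)=CC[C@H]2C(C)(C)CCC[C@]12C | target

Total step count: 8 (step 1 for the enal, steps 2–4 for the aldehyde, steps 5–8 after their union).
Longest linear sequence: 7 steps (3 → 4 → 6 → 7 → 10 → 12 → 13 → 14).

Steps most likely to fail

Step 5. The intermolecular radical addition may show little facial discrimination at C9, and the hindered C10 radical may be reduced before it meets the β-substituted enal. The fallback makes the two bonds one after the other and closes C9–C10 inside a ring-forming transition state; it sets out from 7 and 1 and comes back at 13. Roskamp homologation of 7 (methyl diazoacetate, SnCl2 cat., CH2Cl2) should give methyl 3-oxo-4-[(1S)-2,6,6-trimethylcyclohex-2-en-1-yl]butanoate F1. Ozonolysis of the electron-rich 6,7-olefin of 1 (O3, CH2Cl2, −78 °C; Me2S) should give methyl (2E)-3-methyl-6-oxohex-2-enoate F2. Knoevenagel condensation of F1 with F2 (piperidine, AcOH, benzene, water removal) should give dimethyl (2E,6Z)-3-methyl-7-{[(1S)-2,6,6-trimethylcyclohex-2-en-1-yl]acetyl}octa-2,6-dienedioate F3, expected mainly as the isomer with the side chain cis to the ester and trans to the ketone. HAT-initiated 6-endo radical cyclisation (Fe(acac)3, PhSiH3, EtOH) forms C9–C10 through a chair transition state that turns this olefin geometry into the equatorial 9β side chain, giving dimethyl 7-oxolabd-13E-ene-15,17-dioate F4. Its enol triflate, dimethyl 7-(trifluoromethanesulfonyloxy)labda-7,13E-diene-15,17-dioate F5 (NaH, PhNTf2, THF), is reduced (Pd(OAc)2, PPh3, HCO2H, Et3N, DMF) to dimethyl labda-7,13E-diene-15,17-dioate F6, and i-Bu2AlH converts F6 into 13.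

Step 3. Acid-induced ionisation of the allylic alcohol (erosion of enantiomeric purity, diene formation) may outrun the slow rearrangement next to the quaternary C4. The fallback replaces the sigmatropic shift by a copper-mediated anti-SN2′ substitution; it sets out from 3 and comes back at 7. Reduction of 3 with the mirror-image catalyst ((R)-2-methyl-CBS-oxazaborolidine, BH3·SMe2) should give (1S)-2,4,4-trimethylcyclohex-2-en-1-ol F7, which is esterified (picolinic acid, DCC, DMAP) to (1S)-2,4,4-trimethylcyclohex-2-en-1-yl pyridine-2-carboxylate F8. Picolinate-directed substitution (CH2=CHMgBr, CuBr·SMe2, THF, −40 to 0 °C) delivers the vinyl group to the γ-carbon anti to the leaving group and should give (6S)-6-ethenyl-1,5,5-trimethylcyclohex-1-ene F9. Hydroboration of the vinyl group only (9-BBN; NaOH, H2O2) gives 2-[(1S)-2,6,6-trimethylcyclohex-2-en-1-yl]ethan-1-ol F10, and Dess–Martin oxidation gives 7.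

Step 1. Turnover at the trisubstituted olefin may be slow, and the ruthenium carbene may be lost through coordination of the enal. The fallback replaces metathesis by oxidative cleavage and olefination; it sets out from 1 and comes back at 2. Ozonolysis of the 6,7-olefin of 1 (O3, CH2Cl2, −78 °C; Me2S) should give methyl (2E)-3-methyl-6-oxohex-2-enoate F11 (the same structure as F2), and Wittig reaction with Ph3P=CHCHO (toluene, 80 °C) should give the E-enal 2.

Further compounds
F1 | step 5 | methyl 3-oxo-4-[(1S)-2,6,6-trimethylcyclohex-2-en-1-yl]butanoate | COC(=O)CC(=O)C[C@H]1C(C)(C)CCC=C1C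
F2 | step 5 | methyl (2E)-3-methyl-6-oxohex-2-enoate | COC(=O)/C=C(\C)CCC=O
F3 | step 5 | dimethyl (2E,6Z)-3-methyl-7-{[(1S)-2,6,6-trimethylcyclohex-2-en-1-yl]acetyl}octa-2,6-dienedioate | COC(=O)/C=C(\C)CC/C=C(\C(=O)OC)C(=O)C[C@H]1C(C)(C)CCC=C1C
F4 | step 5 | dimethyl 7-oxolabd-13E-ene-15,17-dioate (5α-H, 9α-H, 10β-CH3; C8 epimers) | COC(=O)/C=C(\C)CC[C@H]1C(C(=O)OC)C(=O)C[C@H]2C(C)(C)CCC[C@]12C
F5 | step 5 | dimethyl 7-(trifluoromethanesulfonyloxy)labda-7,13E-diene-15,17-dioate | COC(=O)/C=C(\C)CC[C@H]1C(C(=O)OC)=C(OS(=O)(=O)C(F)(F)F)C[C@H]2C(C)(C)CCC[C@]12C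
F6 | step 5 | dimethyl labda-7,13E-diene-15,17-dioate | COC(=O)/C=C(\C)CC[C@H]1C(C(=O)OC)=CC[C@H]2C(C)(C)CCC[C@]12C
F7 | step 3 | (1S)-2,4,4-trimethylcyclohex-2-en-1-ol | O[C@H]1CCC(C)(C)C=C1C
F8 | step 3 | (1S)-2,4,4-trimethylcyclohex-2-en-1-yl pyridine-2-carboxylate | O=C(O[C@H]1CCC(C)(C)C=C1C)c1ccccn1
F9 | step 3 | (6S)-6-ethenyl-1,5,5-trimethylcyclohex-1-ene | C=C[C@H]1C(C)(C)CCC=C1C
F10 | step 3 | 2-[(1S)-2,6,6-trimethylcyclohex-2-en-1-yl]ethan-1-ol | OCC[C@H]1C(C)(C)CCC=C1C
F11 | step 1 | methyl (2E)-3-methyl-6-oxohex-2-enoate | COC(=O)/C=C(\C)CCC=O
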